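**Plan**

- Cuts (azulene numbering of the target): the two ester C–O bonds; C6=C7 (ring-closing metathesis); C4–C5 (methallyl Grignard addition to a lactone carbonyl); then C1–C8a and C2–C3 together, the CH2–CH2 bridge of the five-membered ring, by a reductive (3+2) cycloaddition of a silylacetylene with a 3-acylbutenolide.
- Enabling feature: quaternary C8a and carbinol C3 are 1,3-related through C3a, so they are the β-carbon and the carbonyl carbon of an enone C8a=C3a–C3=O. The oxygenated carbons C8 and C4 flank the fusion bond, so O8 and C4 (as C=O) close a γ-lactone across it. This makes the enone a doubly activated butenolide, allows only a cis ring fusion, and puts the bought stereocenter C8 next to the new quaternary carbon.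
- Forward: O-benzyl-L-serine → α-hydroxy ketone → butenolide (temporary lactone ring) → cyclopentene ring by the (3+2) event → lactone opened by a methallyl Grignard reagent → seven-membered ring by metathesis → ketone reduction, aroylation, phenol release.
- Stereochemistry: the serine carbon becomes C8 and is the only stereocenter bought. In the key event it sets C8a (attack anti to CH2OBn), C3a (cis fusion) and C3 (geometry of the O-bound nickel enolate). C4 comes from hydride attack anti to C3.

Key step: step 5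

Remark: the skeleton is numbered as the azulene of the target; 4, 7, 14, 16 and 20 are taken as commercial; butenolide 6 has an acidic γ-hydrogen and is kept away from bases stronger than pyridine.

**Route**

Step 1
Reactants: 1 O-benzyl-L-serine
Product: 2 (2S)-3-(benzyloxy)-2-hydroxypropanoic acid
Conditions: NaNO2, 1 M H2SO4, H2O, 0 °C to rt
Reagents that add atoms: water, O
Why: Diazotisation of the α-amino acid; the carboxylate displaces N2 to an α-lactone that water opens, so double inversion keeps the configuration.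

Step 2
Reactants: 2 (2S)-3-(benzyloxy)-2-hydroxypropanoic acid
Product: 3 (3S)-4-(benzyloxy)-3-hydroxybutan-2-one
Conditions: MeLi (3.5 equiv), THF, –78 to 0 °C; inverse quench into aq. NH4Cl
Reagents that add atoms: methyllithium, [Li]C
Why: Addition of MeLi to the lithium carboxylate gives a gem-dialkoxide that releases the methyl ketone only on work-up (carboxylic acid to methyl ketone), so the stereocenter is never next to a free carbonyl under basic conditions.

Step 3
Reactants: 3 (3S)-4-(benzyloxy)-3-hydroxybutan-2-one; 4 methyl 4-methyl-3-oxopentanoate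
Product: 5 (2S)-1-(benzyloxy)-3-oxobutan-2-yl 4-methyl-3-oxopentanoate
Conditions: xylenes, 135 °C, MeOH distilled off
Reagents that add atoms: none
Why: Thermal transesterification of a β-keto ester through its acylketene needs no base, so the α-acyloxy ketone stereocenter and the β-benzyloxy group should be left alone.

Step 4
Reactants: 5 (2S)-1-(benzyloxy)-3-oxobutan-2-yl 4-methyl-3-oxopentanoate
Product: 6 (5R)-5-[(benzyloxy)methyl]-4-methyl-3-(2-methylpropanoyl)furan-2(5H)-one
Conditions: TiCl4, pyridine, THF, 0 °C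
Reagents that add atoms: none
Why: Intramolecular Knoevenagel condensation of the active methylene with the methyl ketone closes the five-membered lactone; low temperature and a weak base are chosen to spare the acidic γ-hydrogen of the product.

Step 5
Reactants: 6 (5R)-5-[(benzyloxy)methyl]-4-methyl-3-(2-methylpropanoyl)furan-2(5H)-one; 7 ethynyltrimethylsilane
Product: 9 (3R,3aS,6S,6aR)-3-[(benzyloxy)methyl]-6-hydroxy-3a-methyl-6-(propan-2-yl)-5-(trimethylsilyl)-3,3a,6,6a-tetrahydro-1H-cyclopenta[c]furan-1-one, via nickelacycle 8 (not isolated)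
Conditions: Ni(COD)2 (10 mol %), PPh3 (20 mol %), Et3B (3 equiv), MeOH/THF 8:1, 50 °C, slow addition of 7
Reagents that add atoms: none
Why: Proposed new method: zerovalent nickel should couple the doubly activated C3=C4 bond of 6 with the alkyne by oxidative cyclisation to the seven-membered O-bound nickel enolate 8 (new bond from the butenolide β-carbon to the unsubstituted alkyne carbon, silicon next to nickel), methanol protonates the enolate at carbon, the alkenyl–nickel bond then adds to the freed isopropyl ketone, and Et3B returns zerovalent nickel by ethyl transfer, β-hydride elimination and reductive elimination. The closest known reaction type is the nickel-catalysed reductive (3+2) cycloaddition of enals and enones with alkynes to cyclopentenols, which has not been shown on a tetrasubstituted 2-acylbutenolide. The cyclopentene closes by 5-exo-trig attack of the alkenylnickel carbon on the ketone (attack on the lactone carbonyl would give a strained bridged ring) and can only be cis-fused to the lactone. The quaternary carbon is set by approach anti to the benzyloxymethyl group on the neighbouring γ-carbon, the ring-fusion CH by the cis fusion, and the carbinol carbon by the ketone rotamer inherited from the metallacycle, with oxygen on nickel and syn to the quaternary carbon and the isopropyl group turned away from it, which places OH on the convex face cis to the angular methyl. The step needs one alkyne per butenolide, C-protonation of a 1,3-dicarbonyl enolate before the alkenylnickel is protonated, and survival of the acidic γ-hydrogen; the bulky silyl group, the large excess of methanol and the base-free medium are relied on for these.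

Step 6
Reactants: 9 (3R,3aS,6S,6aR)-3-[(benzyloxy)methyl]-6-hydroxy-3a-methyl-6-(propan-2-yl)-5-(trimethylsilyl)-3,3a,6,6a-tetrahydro-1H-cyclopenta[c]furan-1-one
Product: 10 (3R,3aS,6S,6aR)-3-[(benzyloxy)methyl]-6-hydroxy-5-iodo-3a-methyl-6-(propan-2-yl)-3,3a,6,6a-tetrahydro-1H-cyclopenta[c]furan-1-one
Conditions: N-iodosuccinimide, MeCN, 0 °C
Reagents that add atoms: N-iodosuccinimide, O=C1CCC(=O)N1I
Why: ipso-Iododesilylation of a vinylsilane through the β-silyl cation keeps the double-bond position and needs no base, so the β-hydroxy lactone is not exposed to retro-aldol conditions.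

Step 7
Reactants: 10 (3R,3aS,6S,6aR)-3-[(benzyloxy)methyl]-6-hydroxy-5-iodo-3a-methyl-6-(propan-2-yl)-3,3a,6,6a-tetrahydro-1H-cyclopenta[c]furan-1-one
Product: 11 (3R,3aR,6S,6aR)-6-hydroxy-3-(hydroxymethyl)-3a-methyl-6-(propan-2-yl)hexahydro-1H-cyclopenta[c]furan-1-one
Conditions: H2 (1–3 atm), Pd/C, NaOAc, EtOH, rt
Reagents that add atoms: none
Why: One catalytic hydrogenation should saturate the ring alkene, hydrogenolyse the C–I bond and remove the benzyl ether; no stereocenter is created.

Step 8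
Reactants: 11 (3R,3aR,6S,6aR)-6-hydroxy-3-(hydroxymethyl)-3a-methyl-6-(propan-2-yl)hexahydro-1H-cyclopenta[c]furan-1-one
Product: 12 (1R,3aR,4S,6aR)-4-hydroxy-6a-methyl-3-oxo-4-(propan-2-yl)hexahydro-1H-cyclopenta[c]furan-1-carbaldehyde
Conditions: Dess–Martin periodinane, CH2Cl2, 0 °C to rt
Reagents that add atoms: none
Why: Dess–Martin oxidation of the primary alcohol; the tertiary alcohol is inert and the neutral medium avoids epimerisation of the α-acyloxy aldehyde.

Step 9
Reactants: 12 (1R,3aR,4S,6aR)-4-hydroxy-6a-methyl-3-oxo-4-(propan-2-yl)hexahydro-1H-cyclopenta[c]furan-1-carbaldehyde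
Product: 13 (3S,3aR,6S,6aR)-3-ethenyl-6-hydroxy-3a-methyl-6-(propan-2-yl)hexahydro-1H-cyclopenta[c]furan-1-one
Conditions: Ph3PCH3Br, KN(SiMe3)2 (3 equiv of ylide), THF, –78 to 0 °C
Reagents that add atoms: methyltriphenylphosphonium bromide, C[P+](c1ccccc1)(c1ccccc1)c1ccccc1.[Br-]
Why: Wittig methylenation of the aldehyde; the lactone carbonyl does not react with the ylide at low temperature.

Step 10
Reactants: 13 (3S,3aR,6S,6aR)-3-ethenyl-6-hydroxy-3a-methyl-6-(propan-2-yl)hexahydro-1H-cyclopenta[c]furan-1-one; 14 (2-methylprop-2-en-1-yl)magnesium chloride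
Product: 15 1-[(1R,2S,5R)-2-hydroxy-5-[(1S)-1-hydroxyprop-2-en-1-yl]-5-methyl-2-(propan-2-yl)cyclopentyl]-3-methylbut-3-en-1-one
Conditions: 14 (2.2 equiv), THF, –78 °C; AcOH quench at –78 °C
Reagents that add atoms: none
Why: Mono-addition of a Grignard reagent to a γ-lactone: the first equivalent deprotonates the tertiary alcohol, the second adds, and the magnesium hemiketal alkoxide should survive at –78 °C so that the ketone appears only after the quench; 15 equilibrates with its cyclic hemiketal.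

Step 11
Reactants: 15 1-[(1R,2S,5R)-2-hydroxy-5-[(1S)-1-hydroxyprop-2-en-1-yl]-5-methyl-2-(propan-2-yl)cyclopentyl]-3-methylbut-3-en-1-one; 16 3-methylbutanoic anhydride
Product: 17 (1S)-1-[(1R,2R,3S)-3-hydroxy-1-methyl-2-(3-methylbut-3-enoyl)-3-(propan-2-yl)cyclopentyl]prop-2-en-1-yl 3-methylbutanoate
Conditions: pyridine, DMAP (cat.), CH2Cl2, 0 °C
Reagents that add atoms: none
Why: DMAP-catalysed acylation should take the secondary allylic alcohol of the open hydroxy ketone tautomer; the tertiary alcohol and the hemiketal hydroxyl are too hindered, and the weak base should leave the β,γ-unsaturated ketone unconjugated.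

Step 12
Reactants: 17 (1S)-1-[(1R,2R,3S)-3-hydroxy-1-methyl-2-(3-methylbut-3-enoyl)-3-(propan-2-yl)cyclopentyl]prop-2-en-1-yl 3-methylbutanoate
Product: 18 (3S,3aR,8S,8aR)-3-hydroxy-6,8a-dimethyl-4-oxo-3-(propan-2-yl)-1,2,3,3a,4,5,8,8a-octahydroazulen-8-yl 3-methylbutanoate
Conditions: second-generation Grubbs catalyst (5 mol %), 1,4-benzoquinone (10 mol %), CH2Cl2, 40 °C
Reagents that add atoms: none
Why: Ring-closing metathesis of the vinyl and the 1,1-disubstituted alkene, held cis on the cyclopentane, should give the trisubstituted cycloheptene; benzoquinone suppresses ruthenium hydride isomerisation of the β,γ-enone.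

Step 13
Reactants: 18 (3S,3aR,8S,8aR)-3-hydroxy-6,8a-dimethyl-4-oxo-3-(propan-2-yl)-1,2,3,3a,4,5,8,8a-octahydroazulen-8-yl 3-methylbutanoate
Product: 19 (3S,3aS,4R,8S,8aR)-3,4-dihydroxy-6,8a-dimethyl-3-(propan-2-yl)-1,2,3,3a,4,5,8,8a-octahydroazulen-8-yl 3-methylbutanoate
Conditions: NaBH4, CeCl3·7H2O, MeOH, –40 °C
Reagents that add atoms: none
Why: Luche-type 1,2-reduction; hydride should attack C4 on the face that carries the ring-fusion hydrogen, anti to the fully substituted C3 whose isopropyl group screens the other face, which gives the 4R alcohol.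

Step 14
Reactants: 19 (3S,3aS,4R,8S,8aR)-3,4-dihydroxy-6,8a-dimethyl-3-(propan-2-yl)-1,2,3,3a,4,5,8,8a-octahydroazulen-8-yl 3-methylbutanoate; 20 4-(acetyloxy)benzoyl chloride
Product: 21 (3S,3aS,4R,8S,8aR)-4-{[4-(acetyloxy)benzoyl]oxy}-3-hydroxy-6,8a-dimethyl-3-(propan-2-yl)-1,2,3,3a,4,5,8,8a-octahydroazulen-8-yl 3-methylbutanoate
Conditions: pyridine, DMAP, CH2Cl2, 0 to 40 °C
Reagents that add atoms: none
Why: Acylation of the only secondary alcohol; the tertiary alcohol should not react.

Step 15
Reactants: 21 (3S,3aS,4R,8S,8aR)-4-{[4-(acetyloxy)benzoyl]oxy}-3-hydroxy-6,8a-dimethyl-3-(propan-2-yl)-1,2,3,3a,4,5,8,8a-octahydroazulen-8-yl 3-methylbutanoate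
Product: 22 (3S,3aS,4R,8S,8aR)-3-hydroxy-4-[(4-hydroxybenzoyl)oxy]-6,8a-dimethyl-3-(propan-2-yl)-1,2,3,3a,4,5,8,8a-octahydroazulen-8-yl 3-methylbutanoate
Conditions: NH3 (7 M in MeOH), 0 °C
Reagents that add atoms: none
Why: Ammonolysis of the aryl acetate, the only ester with a phenoxide leaving group; the two esters of hindered secondary alcohols should remain.

**Compound list**

1 | O-benzyl-L-serine | N[C@@H](COCc1ccccc1)C(=O)O | starting material
2 | (2S)-3-(benzyloxy)-2-hydroxypropanoic acid | OC(=O)[C@@H](O)COCc1ccccc1 | intermediate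
3 | (3S)-4-(benzyloxy)-3-hydroxybutan-2-one | CC(=O)[C@@H](O)COCc1ccccc1 | intermediate
4 | methyl 4-methyl-3-oxopentanoate | CC(C)C(=O)CC(=O)OC | starting material
5 | (2S)-1-(benzyloxy)-3-oxobutan-2-yl 4-methyl-3-oxopentanoate | CC(C)C(=O)CC(=O)O[C@@H](COCc1ccccc1)C(C)=O | intermediate
6 | (5R)-5-[(benzyloxy)methyl]-4-methyl-3-(2-methylpropanoyl)furan-2(5H)-one | CC(C)C(=O)C1=C(C)[C@H](COCc2ccccc2)OC1=O | intermediate
7 | ethynyltrimethylsilane | C#C[Si](C)(C)C | starting material
8 | seven-membered O-bound nickel enolate (nickelacycle) from 6 and 7, phosphine on nickel not drawn | CC(C)C1=C2C(=O)O[C@@H](COCc3ccccc3)[C@]2(C)C=C([Si](C)(C)C)[Ni]O1 | intermediate (not isolated)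
9 | (3R,3aS,6S,6aR)-3-[(benzyloxy)methyl]-6-hydroxy-3a-methyl-6-(propan-2-yl)-5-(trimethylsilyl)-3,3a,6,6a-tetrahydro-1H-cyclopenta[c]furan-1-one | C(OCc1ccccc1)[C@@H]1OC(=O)[C@@H]2[C@@]1(C)C=C([Si](C)(C)C)[C@]2(O)C(C)C | intermediate
10 | (3R,3aS,6S,6aR)-3-[(benzyloxy)methyl]-6-hydroxy-5-iodo-3a-methyl-6-(propan-2-yl)-3,3a,6,6a-tetrahydro-1H-cyclopenta[c]furan-1-one | C(OCc1ccccc1)[C@@H]1OC(=O)[C@@H]2[C@@]1(C)C=C(I)[C@]2(O)C(C)C | intermediate
11 | (3R,3aR,6S,6aR)-6-hydroxy-3-(hydroxymethyl)-3a-methyl-6-(propan-2-yl)hexahydro-1H-cyclopenta[c]furan-1-one | OC[C@@H]1OC(=O)[C@@H]2[C@@]1(C)CC[C@]2(O)C(C)C | intermediate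
12 | (1R,3aR,4S,6aR)-4-hydroxy-6a-methyl-3-oxo-4-(propan-2-yl)hexahydro-1H-cyclopenta[c]furan-1-carbaldehyde | O=C[C@@H]1OC(=O)[C@@H]2[C@@]1(C)CC[C@]2(O)C(C)C | intermediate
13 | (3S,3aR,6S,6aR)-3-ethenyl-6-hydroxy-3a-methyl-6-(propan-2-yl)hexahydro-1H-cyclopenta[c]furan-1-one | C=C[C@@H]1OC(=O)[C@@H]2[C@@]1(C)CC[C@]2(O)C(C)C | intermediate
14 | (2-methylprop-2-en-1-yl)magnesium chloride | CC(=C)C[Mg]Cl | starting material
15 | 1-[(1R,2S,5R)-2-hydroxy-5-[(1S)-1-hydroxyprop-2-en-1-yl]-5-methyl-2-(propan-2-yl)cyclopentyl]-3-methylbut-3-en-1-one | C=C[C@H](O)[C@]1(C)CC[C@](O)(C(C)C)[C@@H]1C(=O)CC(C)=C | intermediate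
16 | 3-methylbutanoic anhydride | CC(C)CC(=O)OC(=O)CC(C)C | starting material
17 | (1S)-1-[(1R,2R,3S)-3-hydroxy-1-methyl-2-(3-methylbut-3-enoyl)-3-(propan-2-yl)cyclopentyl]prop-2-en-1-yl 3-methylbutanoate | C=C[C@H](OC(=O)CC(C)C)[C@]1(C)CC[C@](O)(C(C)C)[C@@H]1C(=O)CC(C)=C | intermediate
18 | (3S,3aR,8S,8aR)-3-hydroxy-6,8a-dimethyl-4-oxo-3-(propan-2-yl)-1,2,3,3a,4,5,8,8a-octahydroazulen-8-yl 3-methylbutanoate | CC1=C[C@H](OC(=O)CC(C)C)[C@]2(C)CC[C@](O)(C(C)C)[C@@H]2C(=O)C1 | intermediate
19 | (3S,3aS,4R,8S,8aR)-3,4-dihydroxy-6,8a-dimethyl-3-(propan-2-yl)-1,2,3,3a,4,5,8,8a-octahydroazulen-8-yl 3-methylbutanoate | CC1=C[C@H](OC(=O)CC(C)C)[C@]2(C)CC[C@](O)(C(C)C)[C@@H]2[C@H](O)C1 | intermediate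
20 | 4-(acetyloxy)benzoyl chloride | CC(=O)Oc1ccc(cc1)C(Cl)=O | starting material
21 | (3S,3aS,4R,8S,8aR)-4-{[4-(acetyloxy)benzoyl]oxy}-3-hydroxy-6,8a-dimethyl-3-(propan-2-yl)-1,2,3,3a,4,5,8,8a-octahydroazulen-8-yl 3-methylbutanoate | CC1=C[C@H](OC(=O)CC(C)C)[C@]2(C)CC[C@](O)(C(C)C)[C@@H]2[C@H](OC(=O)c2ccc(OC(C)=O)cc2)C1 | intermediate
22 | (3S,3aS,4R,8S,8aR)-3-hydroxy-4-[(4-hydroxybenzoyl)oxy]-6,8a-dimethyl-3-(propan-2-yl)-1,2,3,3a,4,5,8,8a-octahydroazulen-8-yl 3-methylbutanoate | CC1=C[C@H](OC(=O)CC(C)C)[C@]2(C)CC[C@](O)(C(C)C)[C@@H]2[C@H](OC(=O)c2ccc(O)cc2)C1 | target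

**Step count and risks**

Total step count: 15. Longest linear sequence: 15 steps (1 to 22).

Steps most likely to fail:

1. Step 5 (Proposed new method). Possible failures: no oxidative cyclisation at the tetrasubstituted alkene; protonation of the alkenylnickel before the 1,3-dicarbonyl enolate, which gives open-chain reductive coupling; loss of the γ-hydrogen, with racemisation or elimination of benzyl alcohol; poor facial selectivity in the ketone insertion. The fallback uses known chemistry, sets out from 6 and comes back at 11. Hosomi–Sakurai allylation (allyltrimethylsilane, TiCl4, CH2Cl2, –78 °C) anti to the benzyloxymethyl group would give (4R,5R)-5-[(benzyloxy)methyl]-4-methyl-3-(2-methylpropanoyl)-4-(prop-2-en-1-yl)oxolan-2-one F1. Oxidative cleavage of the alkene (OsO4 cat., NaIO4, 2,6-lutidine, dioxane/H2O) would give 2-[(2R,3R)-2-[(benzyloxy)methyl]-3-methyl-4-(2-methylpropanoyl)-5-oxooxolan-3-yl]acetaldehyde F2. Intramolecular McMurry coupling of aldehyde and ketone (TiCl3(DME)1.5, Zn–Cu, DME, reflux, high dilution) would give (3R,3aR,6aS)-3-[(benzyloxy)methyl]-3a-methyl-6-(propan-2-yl)-3,3a,4,6a-tetrahydro-1H-cyclopenta[c]furan-1-one F3. Mukaiyama hydration (Co(acac)2 cat., PhSiH3, O2, THF, rt) should deliver oxygen to the tertiary radical on the convex face and give (3R,3aR,6S,6aR)-3-[(benzyloxy)methyl]-6-hydroxy-3a-methyl-6-(propan-2-yl)hexahydro-1H-cyclopenta[c]furan-1-one F4. Hydrogenolysis (H2, Pd/C, EtOH) would then give 11.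

2. Step 6. Electrophilic iodine next to the tertiary allylic alcohol may trigger a 1,2-shift or ionisation instead of clean ipso-substitution. The fallback sets out from 9 and comes back at 11, and uses the silyl group for a Peterson elimination instead. Hydrogenation (H2, 4 atm, Pd/C, EtOAc) would saturate the vinylsilane and remove the benzyl group to give (3R,3aR,6S,6aR)-6-hydroxy-3-(hydroxymethyl)-3a-methyl-6-(propan-2-yl)-5-(trimethylsilyl)hexahydro-1H-cyclopenta[c]furan-1-one F5 (either C5 epimer). Peterson elimination (BF3·OEt2, CH2Cl2, 0 °C for the anti isomer, KH in THF for the syn isomer) would give (3R,3aR,6aS)-3-(hydroxymethyl)-3a-methyl-6-(propan-2-yl)-3,3a,4,6a-tetrahydro-1H-cyclopenta[c]furan-1-one F6. Mukaiyama hydration as above would give 11. This detour also rewrites the carbinol configuration should the cycloaddition give the other epimer.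

3. Step 10. The hemiketal alkoxide may collapse early so that the allylic Grignard reagent adds twice, or the β-alkoxide may undergo retro-aldol cleavage. The fallback sets out from 13 and comes back at 15. Aminolysis of the lactone (AlMe3, MeNHOMe·HCl, CH2Cl2, 0 °C to rt) would give the Weinreb amide (1R,2S,5R)-2-hydroxy-5-[(1S)-1-hydroxyprop-2-en-1-yl]-N-methoxy-N,5-dimethyl-2-(propan-2-yl)cyclopentane-1-carboxamide F7. Its stable magnesium chelate should take up only one methallyl group from 14 (3.3 equiv, THF, –78 to 0 °C) to give 15.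

Further compounds
F1 | step 5 | (4R,5R)-5-[(benzyloxy)methyl]-4-methyl-3-(2-methylpropanoyl)-4-(prop-2-en-1-yl)oxolan-2-one (C3 epimerisable) | C=CC[C@@]1(C)[C@H](COCc2ccccc2)OC(=O)C1C(=O)C(C)C
F2 | step 5 | 2-[(2R,3R)-2-[(benzyloxy)methyl]-3-methyl-4-(2-methylpropanoyl)-5-oxooxolan-3-yl]acetaldehyde | O=CC[C@@]1(C)[C@H](COCc2ccccc2)OC(=O)C1C(=O)C(C)C
F3 | step 5 | (3R,3aR,6aS)-3-[(benzyloxy)methyl]-3a-methyl-6-(propan-2-yl)-3,3a,4,6a-tetrahydro-1H-cyclopenta[c]furan-1-one | C(OCc1ccccc1)[C@@H]1OC(=O)[C@@H]2[C@@]1(C)CC=C2C(C)C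
F4 | step 5 | (3R,3aR,6S,6aR)-3-[(benzyloxy)methyl]-6-hydroxy-3a-methyl-6-(propan-2-yl)hexahydro-1H-cyclopenta[c]furan-1-one | C(OCc1ccccc1)[C@@H]1OC(=O)[C@@H]2[C@@]1(C)CC[C@]2(O)C(C)C
F5 | step 6 | (3R,3aR,6S,6aR)-6-hydroxy-3-(hydroxymethyl)-3a-methyl-6-(propan-2-yl)-5-(trimethylsilyl)hexahydro-1H-cyclopenta[c]furan-1-one (C5 not defined) | OC[C@@H]1OC(=O)[C@@H]2[C@@]1(C)CC([Si](C)(C)C)[C@]2(O)C(C)C
F6 | step 6 | (3R,3aR,6aS)-3-(hydroxymethyl)-3a-methyl-6-(propan-2-yl)-3,3a,4,6a-tetrahydro-1H-cyclopenta[c]furan-1-one | OC[C@@H]1OC(=O)[C@@H]2[C@@]1(C)CC=C2C(C)C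
F7 | step 10 | (1R,2S,5R)-2-hydroxy-5-[(1S)-1-hydroxyprop-2-en-1-yl]-N-methoxy-N,5-dimethyl-2-(propan-2-yl)cyclopentane-1-carboxamide | C=C[C@H](O)[C@]1(C)CC[C@](O)(C(C)C)[C@@H]1C(=O)N(C)OC
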